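## The problem

The target is an open-chain furanoterpenoid whose three heterocycles are not fused but strung on one chain. A 4-hydroxy-3-methylbutenolide (ring A: O1, lactone carbonyl C2, methyl-bearing C3, enol carbon C4, C5) is joined through a Z exocyclic alkene C5=C6 to the chain C6–C14, and C14 ends on C4 of a 2,4-disubstituted furan (ring B) that carries a furan-3-ylmethyl group (ring C) on its C2. The work is therefore chain assembly with three alkene geometries (Z at C5=C6, E at C9=C10 and at C11=C12) and one lactone closure. The only stereocenter is C7 (S, methyl-bearing); nothing else in the molecule can set it and it can steer nothing else, so it must be bought or made under reagent control and then kept out of any position α to a carbonyl group. In the finished ylidene tetronate C7 is allylic and γ to a vinylogous ester, so strongly basic conditions late in the route are to be avoided as well. The two furans and the doubly activated methylene between them do not survive strong protic or Lewis acids, peracids or other electrophilic oxidants; the diene is acid-sensitive; the free tetronic acid is a strong, chelating acid best carried as its methyl ether to the last step. The feature that opens the molecule is the pair C4/C5: two neighbouring carbons that both stand at carbonyl oxidation level, the enol carbon and the enol-lactone carbon. Carbonyl chemistry of normal polarity joins 1,3- and 1,5-related oxygen functions but not such a 1,2-pair, so one partner must react with inverted polarity: C4, β to the ester carbon C2 in a β-methoxyacrylate, can become a vinyl anion while C5 arrives as an acylating agent. The ketone so formed lies cis to the ester, so O1–C2 can close afterwards through the C5=C6 enol.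

## Retrosynthesis

**Target 25 to methyl tetronate 24 (O–CH3 at C4).** The acidic enol is masked as the methyl ether that the acrylate building block already carries, so no protecting step is spent on it. The forward step must remove a methyl group from a vinylogous carbonate without acid; SN2 attack of a soft thiolate on the methyl carbon does that.

**24 to keto ester 23 (O1–C2).** Opening the lactone bond and returning C5 to a ketone gives acyclic 23, in which ester and ketone are cis on the C3=C4 alkene. The neighbouring cut at C5=C6 (condensing a tetronate C5 anion with an aldehyde) would place C7 α to an aldehyde and invite epimerisation. Forming O1–C5 from an alkyne costs more steps (see Alternative 1). The forward reaction is an enol lactonisation with loss of methanol; it must be mild enough for the furans and should deliver the Z alkene under thermodynamic control.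

**23 to Weinreb amide 16 and acrylate 20 (C4–C5).** This is the strategic cut. It splits the molecule into a four-carbon acrylate that holds C2, C3, C4 and both methyl groups and a chain amide that holds everything else, and it is the only cut that makes the 1,2-dioxygenated pair directly. C4 reacts as the vinyllithium 21 obtained from 20, C5 as the Weinreb carbonyl. An aldehyde at C5 would give the wrong oxidation level. An ester or acid chloride would risk double addition. The forward step asks for clean vinylic metalation, retention of vinyl geometry, and addition in preference to enolisation of the amide.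

**20 to methyl propanoate 17 and methyl formate 18 (C3–C4).** A crossed Claisen formylation followed by O-methylation of the sodium enolate 19 gives 20 in one operation from two bulk esters.

**16 to sulfone 15 and enal 9 (C9=C10).** A Julia–Kocienski olefination joins the two halves at the diene. The sulfone is placed on the saturated, furan-free half, so the sulfide oxidation is over before any furan exists. An alkyl phenyltetrazolyl sulfone with a conjugated aldehyde is the E-selective pairing. The C11=C12 geometry is already fixed in 9. The forward reaction must tolerate the Weinreb amide four atoms from the carbanion.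

**15 back to half-ester 10 (functional-group changes only).** Sulfone 15 comes from sulfide 14, that from hydroxy amide 13, that from lactone 12, and that from methyl hydrogen (R)-3-methylglutarate 10. The five carbons C5–C9 with C7 at their centre are bought in one piece. C7 is β to both termini throughout and cannot epimerise. A four-carbon chiral-pool unit would need two separate one-carbon extensions. The two ends of 10 differ only in ester versus acid; reducing the ester end makes the former acid carbon C5 and gives the S lactone.

**9 back to 3-bromofuran 1 and 4-bromofuran-2-carbaldehyde 2.** Enal 9 comes from aldehyde 8 by an E-selective Wittig reaction (C11=C12). Aldehyde 8 comes from alcohol 7, which arises by opening oxetane with the furyllithium 6 derived from bromide 5 (ring B C4–C14 bond, bringing C14–C12). Bromide 5 comes from carbinol 4 by deoxygenation, and 4 from furan-3-yllithium 3 (made from 1) and aldehyde 2 (inter-ring carbon). The bromine of 2 serves first as a spectator and then as the handle for the chain.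

## Roads not taken

**Alternative 1:** The cut is O1–C5. The enynoic acid A2, with its carboxyl cis to a C5≡C6 alkyne, would be cyclised with AgNO3 (monovalent silver) in a 5-exo-dig lactonisation to the methyl tetronate A1, which is the same compound as 24.
- Merits: the carboxylate adds anti to the metal, so the Z geometry at C5=C6 is set kinetically and stereospecifically. The medium is nearly neutral, which suits the furans. The ring closes in the key step itself.
- Weak points: A2 needs a geometrically defined β-methoxy enynoate and a terminal alkyne whose propargylic carbon is C7. That alkyne would come from an α-methyl aldehyde, the one type of intermediate in which C7 can epimerise. 6-endo-dig closure to a 2-pyranone is the standing competitor for such acids. The diene offers silver a second site of coordination.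
- Comparison: this road is better than the chosen one in how it fixes the Z alkene and in avoiding acid at the ring-closing stage. The chosen plan sets against that a thermodynamic preference for Z, a non-acidic fallback for the closure, a shorter approach to the acyclic precursor, and a stereocenter that is never α to a carbonyl group.

**Alternative 2:** The cut is C9=C10, made by sulfur extrusion. The alkyl allyl sulfone A4 would be halogenated in situ (CBr2F2, KOH on alumina), close to an episulfone and lose SO2 to give the silyl ether diene A3.
- Merits: the two halves are joined by a simple S-alkylation. No aldehyde partner is needed. The reagents are cheap.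
- Weak points: the geometry of the new alkene from alkyl allyl sulfones under these conditions is not reliably E. The sulfide must be oxidised to the sulfone with both electron-rich furans already present, and the halogenating medium is not kind to them either. A3 solves only the diene: it ends at C6 as a protected alcohol, so C5, the C4–C5 bond and ring A are all still to come, by homologation or via an α-methyl aldehyde.
- Comparison: this is a rival to step 10, not to the key step. Step 10 is equally convergent, is expected to be more E-selective, and oxidises sulfur before any furan is present. In favour of A4, it has no electrophile near the carbanion, whereas 15 carries a Weinreb amide. The chosen plan answers that with a Barbier protocol and a carboxylate fallback.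

**Alternative 3:** The cut is C7–C8. The silyl ketene acetal of the (S)-dienyl propanoate A6 would rearrange through a chair (Ireland–Claisen) to the acid A5, creating C7 and the E C9=C10 alkene together.
- Merits: one step sets the stereocenter and an alkene geometry. The E alkene follows from the chair with the alkenyl substituent equatorial. The chirality originates in a carbinol that could be made catalytically.
- Weak points: the configuration at C7 depends on both the enantiopurity of the doubly allylic carbinol and the geometry of the ketene acetal, and errors in the two multiply. The ester is doubly allylic, so rearrangement through the trisubstituted alkene and ionisation both compete. A5 carries its carboxyl at C6, so C7 is α to a carbonyl and epimerisable. A5 still lacks C5 and must be homologated or reduced to the aldehyde before ring A can be attached.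
- Comparison: this road is as good or better in that it does not depend on a purchased chiral building block and forms the E alkene stereospecifically. The chosen plan sets against it a stereocenter that is bought and never epimerisable, five steps from 10 to 16, and no homologation after the stereocenter is in place.

Key step: step 12

Assumption: methyl hydrogen (R)-3-methylglutarate (10) is taken as a purchasable, enantiomerically pure half-ester; if only the S half-ester were at hand, reducing its acid end with BH3·SMe2 would lead to the same lactone 12.

## Route

**Step 1**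
Reactants: 1 3-bromofuran; 2 4-bromofuran-2-carbaldehyde
Product: 4 (4-bromofuran-2-yl)(furan-3-yl)methanol (racemic), via furan-3-yllithium 3 (not isolated)
Conditions: n-BuLi, THF, −78 °C; then 2, −78 °C; aq. NH4Cl
Reagents that add atoms: none
Why: Bromine–lithium exchange on 3-bromofuran is fast at −78 °C and the 3-lithio species keeps its position at that temperature; 1,2-addition to the aldehyde of 2 outruns exchange at its ring bromide. The carbinol centre forms racemic and is removed in step 2.

**Step 2**
Reactants: 4 (4-bromofuran-2-yl)(furan-3-yl)methanol
Product: 5 4-bromo-2-(furan-3-ylmethyl)furan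
Conditions: Et3SiH (excess), CF3CO2H, CH2Cl2, −40 → 0 °C
Reagents that add atoms: none
Why: Ionic hydrogenation: acid ionises the carbinol to a cation stabilised by both furans, and hydride transfer from the silane, present in excess from the start, should outrun Friedel–Crafts attack on a furan ring. The ring bromide is inert.

**Step 3**
Reactants: 5 4-bromo-2-(furan-3-ylmethyl)furan
Product: 7 3-[5-(furan-3-ylmethyl)furan-3-yl]propan-1-ol, via [5-(furan-3-ylmethyl)furan-3-yl]lithium 6 (not isolated)
Conditions: n-BuLi, THF, −78 °C; oxetane, BF3·OEt2, −78 °C; aq. NaHCO3
Reagents that add atoms: oxetane, C1COC1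
Why: Bromine–lithium exchange at −78 °C is faster than deprotonation of the inter-ring methylene or a furan α-position. The aryllithium opens BF3-activated oxetane (Lewis acid-promoted oxetane opening), forming the ring B–C14 bond and delivering C14–C12 with a terminal alcohol.

**Step 4**
Reactants: 7 3-[5-(furan-3-ylmethyl)furan-3-yl]propan-1-ol
Product: 8 3-[5-(furan-3-ylmethyl)furan-3-yl]propanal
Conditions: Dess–Martin periodinane, NaHCO3, CH2Cl2, 0 °C → rt
Reagents that add atoms: none
Why: Dess–Martin oxidation of a primary alcohol under buffered, non-acidic conditions that furans tolerate; it stops at the aldehyde.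

**Step 5**
Reactants: 8 3-[5-(furan-3-ylmethyl)furan-3-yl]propanal
Product: 9 (2E)-5-[5-(furan-3-ylmethyl)furan-3-yl]-2-methylpent-2-enal
Conditions: Ph3P=C(Me)CHO, toluene, 80 °C
Reagents that add atoms: 2-(triphenyl-λ5-phosphanylidene)propanal, CC(C=O)=P(c1ccccc1)(c1ccccc1)c1ccccc1
Why: Wittig olefination with a stabilised formyl ylide is E-selective and sets the C11=C12 geometry. The enal product is less electrophilic than 8, which limits a second olefination.

**Step 6**
Reactants: 10 methyl hydrogen (R)-3-methylglutarate [(3R)-5-methoxy-3-methyl-5-oxopentanoic acid]
Product: 12 (4S)-4-methyloxan-2-one, via (3S)-5-hydroxy-3-methylpentanoic acid 11 (not isolated)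
Conditions: LiBH4, THF, 0 °C → rt; then 2 M HCl, rt
Reagents that add atoms: none
Why: Chemoselective borohydride reduction: the first hydride equivalent turns the acid into an inert carboxylate and the methyl ester is reduced; acidification lactonises the hydroxy acid. C7 is not touched; because the ester end is the one reduced, the R half-ester gives the S lactone with the former acid carbon as C5.

**Step 7**
Reactants: 12 (4S)-4-methyloxan-2-one
Product: 13 (3S)-5-hydroxy-N-methoxy-N,3-dimethylpentanamide
Conditions: MeNHOMe·HCl, AlMe3, CH2Cl2, 0 °C → rt; aq. potassium sodium tartrate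
Reagents that add atoms: N,O-dimethylhydroxylamine hydrochloride, CNOC.Cl
Why: Weinreb aminolysis of a lactone by the aluminium amide formed from AlMe3 and the amine hydrochloride. The hydroxy amide is taken on at once to forestall relactonisation.

**Step 8**
Reactants: 13 (3S)-5-hydroxy-N-methoxy-N,3-dimethylpentanamide
Product: 14 (3R)-N-methoxy-N,3-dimethyl-5-[(1-phenyl-1H-tetrazol-5-yl)sulfanyl]pentanamide
Conditions: 1-phenyl-1H-tetrazole-5-thiol, PPh3, DIAD, THF, 0 °C → rt
Reagents that add atoms: 1-phenyl-1H-tetrazole-5-thiol, Sc1nnnn1-c1ccccc1
Why: Mitsunobu thioetherification of a primary alcohol with an acidic thiol, SN2 at C9. C7 is untouched; its descriptor changes to R only because sulfur raises the priority of that arm.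

**Step 9**
Reactants: 14 (3R)-N-methoxy-N,3-dimethyl-5-[(1-phenyl-1H-tetrazol-5-yl)sulfanyl]pentanamide
Product: 15 (3R)-N-methoxy-N,3-dimethyl-5-[(1-phenyl-1H-tetrazol-5-yl)sulfonyl]pentanamide
Conditions: (NH4)6Mo7O24·4H2O (cat.), 30% H2O2, EtOH, 0 °C → rt
Reagents that add atoms: hydrogen peroxide, OO
Why: Molybdate-catalysed peroxide oxidation of sulfide to sulfone, the standard entry to Julia–Kocienski reagents. It is placed here because the molecule contains no furan or alkene yet.

**Step 10**
Reactants: 15 (3R)-N-methoxy-N,3-dimethyl-5-[(1-phenyl-1H-tetrazol-5-yl)sulfonyl]pentanamide; 9 (2E)-5-[5-(furan-3-ylmethyl)furan-3-yl]-2-methylpent-2-enal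
Product: 16 (3S,5E,7E)-10-[5-(furan-3-ylmethyl)furan-3-yl]-N-methoxy-N,3,7-trimethyldeca-5,7-dienamide
Conditions: KN(SiMe3)2 added to 15 + 9, DME, −78 °C → rt; aq. NH4Cl
Reagents that add atoms: none
Why: Julia–Kocienski olefination: the potassium sulfonyl carbanion adds to the enal, then Smiles rearrangement and loss of SO2 and tetrazololate form C9=C10; phenyltetrazolyl sulfones with a potassium counter-ion in DME and conjugated aldehydes favour the E alkene. The Barbier mode keeps the carbanion short-lived so that addition to the aldehyde should outrun attack on the internal Weinreb amide.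

**Step 11**
Reactants: 17 methyl propanoate; 18 methyl formate
Product: 20 methyl (E)-3-methoxy-2-methylprop-2-enoate, via sodium (E)-3-methoxy-2-methyl-3-oxoprop-1-en-1-olate 19 (not isolated)
Conditions: NaH, Et2O, 0 °C → rt; then Me2SO4, DMF, rt
Reagents that add atoms: dimethyl sulfate, COS(=O)(=O)OC
Why: Crossed Claisen condensation (methyl formate cannot enolise) gives the formyl ester as its sodium enolate, which the hard electrophile dimethyl sulfate alkylates on oxygen in a dipolar aprotic solvent. The E enol ether (methoxy trans to ester, vinylic hydrogen cis to ester) is the expected major and more stable isomer and is purified by distillation.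

**Step 12**
Reactants: 20 methyl (E)-3-methoxy-2-methylprop-2-enoate; 16 (3S,5E,7E)-10-[5-(furan-3-ylmethyl)furan-3-yl]-N-methoxy-N,3,7-trimethyldeca-5,7-dienamide
Product: 23 methyl (2E,6S,8E,10E)-13-[5-(furan-3-ylmethyl)furan-3-yl]-3-methoxy-2,6,10-trimethyl-4-oxotrideca-2,8,10-trienoate (ester cis to ketone), via methyl (E)-3-lithio-3-methoxy-2-methylprop-2-enoate 21 (not isolated), via chelated lithium hemiaminal alkoxide 22 (not isolated)
Conditions: 20 (excess), LiN(i-Pr)2, THF, −90 °C; then 16, −90 → −78 °C; AcOH, −78 °C
Reagents that add atoms: none
Why: Lithium diisopropylamide removes the vinylic hydrogen at C4, which is acidified by the geminal methoxy group and lies cis to the ester whose carbonyl oxygen holds the lithium, giving vinyllithium 21 as an acyl-anion equivalent for C4. 21 adds to the Weinreb carbonyl C5 of 16 to form the five-membered N-methoxy chelate 22, which does not collapse until protonated, so the ketone is released only on quench and cannot add a second time. The closest known reaction types are the Weinreb ketone synthesis with heteroatom-stabilised vinyllithiums and the capture of β-lithiated β-methoxyacrylates by aldehydes and ketones. No ring closes and no stereocenter is formed; C7 is β to the amide carbonyl and cannot epimerise. Vinylic metalation in preference to attack on the ester is secured by the methoxy group and ester coordination at low temperature. Retention of the vinyl geometry, which puts ester and new ketone cis, is secured by the internal chelate and by never warming 21. Addition in preference to enolisation of the amide α-methylene is favoured by keeping 20 in slight excess over the base, so that no free amide base remains, and 21 in excess over 16. The cold acetic acid quench prevents 22 from lactonising onto the neighbouring ester before the ketone is set free.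

**Step 13**
Reactants: 23 methyl (2E,6S,8E,10E)-13-[5-(furan-3-ylmethyl)furan-3-yl]-3-methoxy-2,6,10-trimethyl-4-oxotrideca-2,8,10-trienoate
Product: 24 (5Z)-5-[(2S,4E,6E)-9-[5-(furan-3-ylmethyl)furan-3-yl]-2,6-dimethylnona-4,6-dienylidene]-4-methoxy-3-methylfuran-2(5H)-one
Conditions: camphorsulfonic acid (cat.), 5 Å molecular sieves, toluene, 80 °C
Reagents that add atoms: none
Why: Acid-catalysed enol lactonisation of a cis γ-keto enoate: the C5 oxygen attacks the ester carbon C2 (5-exo-trig), and loss of methanol, taken up by the sieves, gives the ylidene butenolide. Reversible protonation puts C5=C6 under thermodynamic control, which favours Z (C7 beside O1, away from the C4 methoxy group). Any drift of the push-pull C3=C4 geometry in 23 is harmless because only the cis isomer is drained into the lactone.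

**Step 14**
Reactants: 24 (5Z)-5-[(2S,4E,6E)-9-[5-(furan-3-ylmethyl)furan-3-yl]-2,6-dimethylnona-4,6-dienylidene]-4-methoxy-3-methylfuran-2(5H)-one
Product: 25 (5Z)-5-[(2S,4E,6E)-9-[5-(furan-3-ylmethyl)furan-3-yl]-2,6-dimethylnona-4,6-dienylidene]-4-hydroxy-3-methylfuran-2(5H)-one (CNP0222779.1)
Conditions: n-PrSH, n-BuLi, HMPA, 0 °C; then 24, rt; cold 1 M HCl
Reagents that add atoms: none
Why: SN2 demethylation of a methyl tetronate by a soft thiolate in a dipolar aprotic solvent; the tetronate anion is an excellent leaving group, and once formed it protects the ring from further nucleophilic attack. The weakly basic thiolate should leave C7 and the alkene geometries alone, and mild acidification releases the tetronic acid.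

## Compound list

1 | 3-bromofuran | Brc1ccoc1 | starting material
2 | 4-bromofuran-2-carbaldehyde | O=Cc1cc(Br)co1 | starting material
3 | furan-3-yllithium | [Li]c1ccoc1 | intermediate
4 | (4-bromofuran-2-yl)(furan-3-yl)methanol (racemic) | OC(c1ccoc1)c1cc(Br)co1 | intermediate
5 | 4-bromo-2-(furan-3-ylmethyl)furan | Brc1coc(Cc2ccoc2)c1 | intermediate
6 | [5-(furan-3-ylmethyl)furan-3-yl]lithium | [Li]c1coc(Cc2ccoc2)c1 | intermediate
7 | 3-[5-(furan-3-ylmethyl)furan-3-yl]propan-1-ol | OCCCc1coc(Cc2ccoc2)c1 | intermediate
8 | 3-[5-(furan-3-ylmethyl)furan-3-yl]propanal | O=CCCc1coc(Cc2ccoc2)c1 | intermediate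
9 | (2E)-5-[5-(furan-3-ylmethyl)furan-3-yl]-2-methylpent-2-enal | O=C/C(C)=C/CCc1coc(Cc2ccoc2)c1 | intermediate
10 | methyl hydrogen (R)-3-methylglutarate [(3R)-5-methoxy-3-methyl-5-oxopentanoic acid] | COC(=O)C[C@H](C)CC(=O)O | starting material
11 | (3S)-5-hydroxy-3-methylpentanoic acid | OCC[C@H](C)CC(=O)O | intermediate
12 | (4S)-4-methyloxan-2-one | O=C1C[C@@H](C)CCO1 | intermediate
13 | (3S)-5-hydroxy-N-methoxy-N,3-dimethylpentanamide | CON(C)C(=O)C[C@@H](C)CCO | intermediate
14 | (3R)-N-methoxy-N,3-dimethyl-5-[(1-phenyl-1H-tetrazol-5-yl)sulfanyl]pentanamide | CON(C)C(=O)C[C@@H](C)CCSc1nnnn1-c1ccccc1 | intermediate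
15 | (3R)-N-methoxy-N,3-dimethyl-5-[(1-phenyl-1H-tetrazol-5-yl)sulfonyl]pentanamide | CON(C)C(=O)C[C@@H](C)CCS(=O)(=O)c1nnnn1-c1ccccc1 | intermediate
16 | (3S,5E,7E)-10-[5-(furan-3-ylmethyl)furan-3-yl]-N-methoxy-N,3,7-trimethyldeca-5,7-dienamide | CON(C)C(=O)C[C@@H](C)C/C=C/C(C)=C/CCc1coc(Cc2ccoc2)c1 | intermediate
17 | methyl propanoate | CCC(=O)OC | starting material
18 | methyl formate | COC=O | starting material
19 | sodium (E)-3-methoxy-2-methyl-3-oxoprop-1-en-1-olate | [Na+].[O-]/C=C(C)/C(=O)OC | intermediate
20 | methyl (E)-3-methoxy-2-methylprop-2-enoate | CO/C=C(C)/C(=O)OC | intermediate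
21 | methyl (E)-3-lithio-3-methoxy-2-methylprop-2-enoate (lithium cis to ester) | COC(=O)/C(C)=C(/OC)[Li] | intermediate
22 | lithium salt of methyl (2E,6S,8E,10E)-13-[5-(furan-3-ylmethyl)furan-3-yl]-4-hydroxy-3-methoxy-4-[methoxy(methyl)amino]-2,6,10-trimethyltrideca-2,8,10-trienoate (tetrahedral adduct, both C4 epimers) | COC(=O)/C(C)=C(OC)\C([O-])(N(C)OC)C[C@@H](C)C/C=C/C(C)=C/CCc1coc(Cc2ccoc2)c1.[Li+] | intermediate
23 | methyl (2E,6S,8E,10E)-13-[5-(furan-3-ylmethyl)furan-3-yl]-3-methoxy-2,6,10-trimethyl-4-oxotrideca-2,8,10-trienoate | COC(=O)/C(C)=C(OC)\C(=O)C[C@@H](C)C/C=C/C(C)=C/CCc1coc(Cc2ccoc2)c1 | intermediate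
24 | (5Z)-5-[(2S,4E,6E)-9-[5-(furan-3-ylmethyl)furan-3-yl]-2,6-dimethylnona-4,6-dienylidene]-4-methoxy-3-methylfuran-2(5H)-one | CC1=C(OC)/C(=C/[C@@H](C)C/C=C/C(C)=C/CCc2coc(Cc3ccoc3)c2)OC1=O | intermediate
25 | (5Z)-5-[(2S,4E,6E)-9-[5-(furan-3-ylmethyl)furan-3-yl]-2,6-dimethylnona-4,6-dienylidene]-4-hydroxy-3-methylfuran-2(5H)-one | CC1=C(O)/C(=C/[C@@H](C)C/C=C/C(C)=C/CCc2coc(Cc3ccoc3)c2)OC1=O | target

## Step count and risks

Total: 14 steps. Longest linear sequence: 9 steps (steps 1–5, 10, 12, 13, 14, from 3-bromofuran 1).

**Step 12 (key step).** The most likely failure is proton transfer from the α-methylene of amide 16 to the basic vinyllithium in place of addition. Decay of 21 by self-condensation before it meets the amide, and closure of adduct 22 onto the neighbouring ester if the mixture warms, are the other risks. The fallback keeps the C4–C5 bond and the same nucleophile but uses a faster electrophile and adjusts the oxidation level afterwards. It sets out from 16: reduction with i-Bu2AlH at −78 °C gives (3S,5E,7E)-10-[5-(furan-3-ylmethyl)furan-3-yl]-3,7-dimethyldeca-5,7-dienal F1. Addition of 21 to this aldehyde is expected to outrun any proton transfer, and the alkoxide lactonises onto the cis ester on warming to give 5-[(2S,4E,6E)-9-[5-(furan-3-ylmethyl)furan-3-yl]-2,6-dimethylnona-4,6-dienyl]-4-methoxy-3-methylfuran-2(5H)-one F2 as a mixture of C5 epimers. Deprotonation of C5 with LiN(i-Pr)2 at −78 °C and trapping with PhSeCl gives 5-[(2S,4E,6E)-9-[5-(furan-3-ylmethyl)furan-3-yl]-2,6-dimethylnona-4,6-dienyl]-4-methoxy-3-methyl-5-(phenylselanyl)furan-2(5H)-one F3. Oxidation with NaIO4 and syn elimination of the selenoxide towards C6 is expected to give the ylidene, which can be equilibrated to Z with a trace of iodine. The detour returns to the route at 24 and bypasses step 13.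

**Step 13.** The likely failure is acid-induced degradation of the furan rings, or acid-promoted migration within the diene, before methanol is lost. The fallback avoids acid altogether and sets out from 23. Me3SnOH in 1,2-dichloroethane at 80 °C should cleave the methyl ester under neutral conditions, and the cis keto acid closes to its ring tautomer 5-hydroxy-5-[(2S,4E,6E)-9-[5-(furan-3-ylmethyl)furan-3-yl]-2,6-dimethylnona-4,6-dienyl]-4-methoxy-3-methylfuran-2(5H)-one F4. Acetylation of the lactol hydroxyl with Ac2O, Et3N and 4-(dimethylamino)pyridine, followed by base-induced elimination of acetic acid, returns to the route at 24.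

**Step 10.** The likely failure is intramolecular acylation of the sulfonyl carbanion by the Weinreb amide through a five-membered transition state. Partial loss of E-selectivity at C9=C10 is the second risk. The fallback removes the internal electrophile by carrying C5 as a carboxylate through the olefination. It sets out from lactone 12.
- HBr in acetic acid opens the lactone to (3R)-5-bromo-3-methylpentanoic acid F5.
- 1-Phenyl-1H-tetrazole-5-thiol and K2CO3 give (3R)-3-methyl-5-[(1-phenyl-1H-tetrazol-5-yl)sulfanyl]pentanoic acid F6.
- The molybdate/H2O2 oxidation of step 9 gives (3R)-3-methyl-5-[(1-phenyl-1H-tetrazol-5-yl)sulfonyl]pentanoic acid F7.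
- The dianion of F7, formed with two equivalents of KN(SiMe3)2, is joined with enal 9 to give (3S,5E,7E)-10-[5-(furan-3-ylmethyl)furan-3-yl]-3,7-dimethyldeca-5,7-dienoic acid F8.
- Carbodiimide coupling with MeNHOMe·HCl returns to the route at 16.

**Step 2.** The likely failure is cationic oligomerisation: the furyl-stabilised cation alkylates the free α-positions of another furan ring faster than it takes hydride from the silane. The fallback replaces cation chemistry by a basic reduction and sets out from 4. Oxidation with MnO2 gives (4-bromofuran-2-yl)(furan-3-yl)methanone F9. Hydrazine hydrate converts it into the hydrazone of (4-bromofuran-2-yl)(furan-3-yl)methanone F10, which is heated with KOH in diethylene glycol (Wolff–Kishner reduction, Huang-Minlon procedure) to return to the route at 5.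

## Further compounds

F1 | step 12 | (3S,5E,7E)-10-[5-(furan-3-ylmethyl)furan-3-yl]-3,7-dimethyldeca-5,7-dienal | O=CC[C@@H](C)C/C=C/C(C)=C/CCc1coc(Cc2ccoc2)c1
F2 | step 12 | 5-[(2S,4E,6E)-9-[5-(furan-3-ylmethyl)furan-3-yl]-2,6-dimethylnona-4,6-dienyl]-4-methoxy-3-methylfuran-2(5H)-one (C5 epimers) | CC1=C(OC)C(C[C@@H](C)C/C=C/C(C)=C/CCc2coc(Cc3ccoc3)c2)OC1=O
F3 | step 12 | 5-[(2S,4E,6E)-9-[5-(furan-3-ylmethyl)furan-3-yl]-2,6-dimethylnona-4,6-dienyl]-4-methoxy-3-methyl-5-(phenylselanyl)furan-2(5H)-one (C5 epimers) | CC1=C(OC)C([Se]c2ccccc2)(C[C@@H](C)C/C=C/C(C)=C/CCc2coc(Cc3ccoc3)c2)OC1=O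
F4 | step 13 | 5-hydroxy-5-[(2S,4E,6E)-9-[5-(furan-3-ylmethyl)furan-3-yl]-2,6-dimethylnona-4,6-dienyl]-4-methoxy-3-methylfuran-2(5H)-one (C5 epimers) | CC1=C(OC)C(O)(C[C@@H](C)C/C=C/C(C)=C/CCc2coc(Cc3ccoc3)c2)OC1=O
F5 | step 10 | (3R)-5-bromo-3-methylpentanoic acid | OC(=O)C[C@@H](C)CCBr
F6 | step 10 | (3R)-3-methyl-5-[(1-phenyl-1H-tetrazol-5-yl)sulfanyl]pentanoic acid | OC(=O)C[C@@H](C)CCSc1nnnn1-c1ccccc1
F7 | step 10 | (3R)-3-methyl-5-[(1-phenyl-1H-tetrazol-5-yl)sulfonyl]pentanoic acid | OC(=O)C[C@@H](C)CCS(=O)(=O)c1nnnn1-c1ccccc1
F8 | step 10 | (3S,5E,7E)-10-[5-(furan-3-ylmethyl)furan-3-yl]-3,7-dimethyldeca-5,7-dienoic acid | OC(=O)C[C@@H](C)C/C=C/C(C)=C/CCc1coc(Cc2ccoc2)c1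
F9 | step 2 | (4-bromofuran-2-yl)(furan-3-yl)methanone | O=C(c1ccoc1)c1cc(Br)co1
F10 | step 2 | (4-bromofuran-2-yl)(furan-3-yl)methanone hydrazone | NN=C(c1ccoc1)c1cc(Br)co1
A1 | alternative 1 | (5Z)-5-[(2S,4E,6E)-9-[5-(furan-3-ylmethyl)furan-3-yl]-2,6-dimethylnona-4,6-dienylidene]-4-methoxy-3-methylfuran-2(5H)-one | CC1=C(OC)/C(=C/[C@@H](C)C/C=C/C(C)=C/CCc2coc(Cc3ccoc3)c2)OC1=O
A2 | alternative 1 | (2E,6S,8E,10E)-13-[5-(furan-3-ylmethyl)furan-3-yl]-3-methoxy-2,6,10-trimethyltrideca-2,8,10-trien-4-ynoic acid (carboxyl cis to the alkyne) | OC(=O)/C(C)=C(OC)\C#C[C@@H](C)C/C=C/C(C)=C/CCc1coc(Cc2ccoc2)c1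
A3 | alternative 2 | tert-butyl-[(2S,4E,6E)-9-[5-(furan-3-ylmethyl)furan-3-yl]-2,6-dimethylnona-4,6-dienoxy]dimethylsilane | CC(C)(C)[Si](C)(C)OC[C@@H](C)C/C=C/C(C)=C/CCc1coc(Cc2ccoc2)c1
A4 | alternative 2 | tert-butyl-[(2S)-4-[(2E)-5-[5-(furan-3-ylmethyl)furan-3-yl]-2-methylpent-2-enyl]sulfonyl-2-methylbutoxy]dimethylsilane | CC(C)(C)[Si](C)(C)OC[C@@H](C)CCS(=O)(=O)C/C(C)=C/CCc1coc(Cc2ccoc2)c1
A5 | alternative 3 | (2S,4E,6E)-9-[5-(furan-3-ylmethyl)furan-3-yl]-2,6-dimethylnona-4,6-dienoic acid | OC(=O)[C@@H](C)C/C=C/C(C)=C/CCc1coc(Cc2ccoc2)c1
A6 | alternative 3 | (3S,4E)-7-[5-(furan-3-ylmethyl)furan-3-yl]-4-methylhepta-1,4-dien-3-yl propanoate | CCC(=O)O[C@@H](C=C)/C(C)=C/CCc1coc(Cc2ccoc2)c1
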